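Start with the nucleophile. In these flasks electrophile meets nucleophile to give target, and the question is how much electrophile has reacted at the end.

the same everywhere: electrophile 20 mM
- Sunday's: nucleophile 19 mM; run made earlier
- Monday's: nucleophile 31 mM; run made earlier
- summer: nucleophile 30.0 mM; time 40 min
- autumn: nucleophile 39.0 mM; time 40 min

- Sunday's (time / min: electrophile / %, target / %): 2.50: 98.8, 2.3; 5.00: 96.0, 3.9; 12.0: 90.4, 8.9; 30.0: 79.7, 16.7
- Monday's (time / min: electrophile / %, target / %): 2.50: 96.8, 3.3; 5.00: 93.4, 6.8; 12.0: 84.6, 13.8; 30.0: 67.9, 25.7

(scatter of a reading: 0.3 percentage points)

- a reading or a percentage of target counts all its forms, free or not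

- part of the electrophile that has reacted at the end, summer
- part of the electrophile that has reacted at the end, autumn
- what raising the concentration of nucleophile from its lowest to its highest value here does to the part of the electrophile that has reacted (changes below 5 percentage points count as none) (no change / it falls / it rises)

By 30.0 min, Sunday's run has lost electrophile at 0.00756 min⁻¹ and Monday's at 0.0129 min⁻¹. That is 1.71 times the pace for 1.63 times the nucleophile, so we treat the loss as pseudo-first-order in electrophile, its pace set by c_nucleophile.

We assume one nucleophile is used per electrophile. The mean c_nucleophile is then the charge less half of what was used, and dividing each pace by it gives a constant k: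

Sunday: 17.0 mM, k = 4.46 × 10⁻⁴ mM⁻¹ min⁻¹

Monday: 27.8 mM, k = 4.64 × 10⁻⁴ mM⁻¹ min⁻¹

We carry the mean, 4.55 × 10⁻⁴ mM⁻¹ min⁻¹, in one quantity: half-life = ln(2) / (k · mean c_nucleophile).

Now our own ladder, fastest rung first, with mean c_nucleophile from a first pass at the loss.

Autumn: 33.9 mM, half-life 44.9 min, reacted 46.1%

Summer: 25.8 mM, half-life 59.1 min, reacted 37.5%

Summer's electrophile thus goes more slowly than autumn's, and the gap between the two answers is 8.6 percentage points.

The slowest rung is a shortfall. At 30.0 min, Monday's run has lost 32 points of electrophile, and a smaller 6.4 points of that is missing from target. We read k from the electrophile's loss up to 30.0 min, so any pull on the electrophile from the step behind that shortfall sits in k as far as that time, while summer and autumn run on to 40 min.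

The forecast says 37.5% for summer, 46% for autumn, and it rises, holding that “target is probably being slowly lost afterwards”. It uses the same law as ours, so the likeness is no check.

The flask gives 38.2% for summer and 46.7% for autumn: it rises, by 8.4 points.

    electrophile + nucleophile → acid set free + target (k = 0.464 M⁻¹ min⁻¹)
    nucleophile + acid set free ⇌ protonated nucleophile, settled at all times (K = 570 M⁻¹)
    electrophile + target → side product (k = 0.456 M⁻¹ min⁻¹)
    crystals ⇌ target, rate k4*(cs4 - [target]) while solid is left; crystals form when [target] > cs4 (solubility = 12.0 mM, k = 0.314 min⁻¹)

Summer keeps 62% of its electrophile, where the half-life of 59.1 min left 62.5%. Autumn's answer moves by 5 points once its nucleophile slips to 33.5 mM or 44.9 mM, or its time to 33.7 min or 47.2 min, and a run that far off would put the forecast out. A neighbour of summer charged with 7.5 mM of nucleophile keeps 55% of it free, a mean of 5.83 mM. Its half-life is 261 min, which gives 10.1% reacted, and that flask gives 11.4%.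

(The numbers in the tables are calculated for substances that don't exist; noise was put on by code.)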